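The open dimer Jc and the ring family R = Jb + Jd (Jd appears after Jb) divide what leaves Ja, and the question is how the flask divides it.

| flask | Ja | remark | time |
|---|---|---|---|
| maple | 0.15 M | run made earlier |  |
| birch | 0.22 M | run made earlier |  |
| flask | 0.30 M |  | 80 min |

| run | time / min | Jd / % | Jb / % | Ja / % | Jc / % |
|---|---|---|---|---|---|
| maple | 8.00 | 0 | 2.8 | 91.3 | 5.2 |
| maple | 12.0 | 1.4 | 4.1 | 87.0 | 8.6 |
| maple | 20.0 | 0 | 6.3 | 80.8 | 12.9 |
| maple | 40.0 | 2.0 | 9.1 | 66.6 | 20.6 |
| maple | 60.0 | 4.0 | 12.4 | 55.8 | 26.1 |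
| maple | 90.0 | 6.8 | 16.5 | 44.6 | 31.7 |
| birch | 8.00 | 0 | 2.8 | 88.3 | 7.9 |
| birch | 12.0 | 0 | 4.0 | 83.4 | 11.9 |
| birch | 20.0 | 0.3 | 6.1 | 75.6 | 16.8 |
| birch | 40.0 | 2.5 | 10.3 | 60.8 | 28.2 |
| birch | 60.0 | 3.4 | 13.2 | 49.0 | 34.7 |
| birch | 90.0 | 5.8 | 13.7 | 38.3 | 41.5 |

(each reading ± 0.5 percentage points)

- percent here means Ja units held: one Jc counts as two
- the analysis behind the earlier runs scatters by 0.5 percentage points, standard deviation
- a reading or a percentage of Jb counts all its forms, free or not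

- the species in which most of what was charged as Ja, at 80 min sits (Jc / Jb / Jd / Ja)
- the largest share itself, whichever of these holds it, in percent of the Ja charged

At 8.00 min, Jb reads 2.8 % in both runs, while Jc rises from 5.2 % in maple to 7.9 % in birch. So two times compete: a ring time 1/k, the same in both runs, and a dimer time that shortens with the charge c. The ring time over the starting dimer time is the selectivity factor S = σc, with σ its value per unit of charge and a the fraction of Ja left.

Jc/R ≈ S(1 + a)/2

The last readings give σ = 12.5 M⁻¹ in maple and 14.0 M⁻¹ in birch, with mean 13.3 M⁻¹. For the flask, S = 3.98. Integrating da/dt = −ka(1 + Sa) with maple's own S through maple's last reading gives k = 0.00386 min⁻¹. The flask's ring time is then 259 min against a starting dimer time of 65.1 min.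

a = E/(1 + S(1 − E)), E = exp(−kt)

R = ln[(1 + S)/(1 + Sa)]/S

Jc = 1 − a − R

At 80 min this gives the flask Ja 35.7 %, R 18.1 % and Jc 46.2 %, the most of the three.

The forecast names Jc at 46.3 %, within 44 % to 49 %: “Jc therefore holds the largest share.”

The flask holds 46.4 % in Jc. Crystals of Je, a solid form counted in Jb, hold 5.64 % at 80.0 min, and their growth makes no difference to Jc. At 40.0 min, the same S gives Jc 34.1 %, and the flask stands at 34.3 %.

    Ja → Jb (k = 6.40 × 10⁻⁵ s⁻¹)
    2 Ja → Jc (k = 4.30 × 10⁻⁴ M⁻¹ s⁻¹)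
    Jb → Jd (k = 1.40 × 10⁻⁴ s⁻¹)
    Je ⇌ Jb, rate k4*(cs4 - [Jb]) while solid is left; crystals form when [Jb] > cs4 (solubility = 19.0 mM, k = 0.00100 s⁻¹)

A neighbour flask, charged with 0.51 M of Ja and read at the same time, has S = 6.77, which with the same k gives Jc 58.5 %. Its computed Jc is 58.8 %.

(The numbers in the tables were computed for an exercise, and the scatter is random.)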